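**Retrosynthetic overview**
1. The 14-membered ring is closed last, at C11–C12, by an intramolecular alkylzinc/alkenyl iodide (Negishi) coupling of seco-diiodide 28.
2. The C6–C7 bond comes from a late union of lactone aldehyde 19 (C13 skeleton) with iodo-enyne 24 (C7) by hydrozirconation/alkenylzinc addition, which sets C6 and 7E.
3. The ε-lactone is the first ring: a Shi epoxide is opened 7-exo at its tertiary carbon by the acrylic acid (C1–O with inversion), and the freed C14–OH is acetylated.
4. Epoxide precursor 13 comes from a B-alkyl Suzuki union of acrylate 8 (C4 set by Rh-catalysed vinyl conjugate addition) with E-alkenyl iodide 11.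
5. Fragment 24 comes from but-2-yn-1-ol (hydroalumination/iodination fixes 10Z) and propynyl Grignard. Ring order: ε-lactone, then carbocycle.

Assumption: ring carbons of the target are numbered C1 (O-bearing quaternary C), C2, C3, C4 (CH carrying the acrylate carbon), C5, C6 (CHOH), C7=C8, C9, C10=C11, C12, C13, C14 (CHOAc); compounds 1, 2, 4, 9, 20 and 23 are bought.

**Step 1**
Reactants: 1 4,4-dimethoxybut-1-ene; 2 methyl acrylate
Product: 3 methyl (2E)-5,5-dimethoxypent-2-enoate
Conditions: second-generation Grubbs catalyst RuCl2(=CHPh)(H2IMes)(PCy3) (2 mol%), 2 (3 equiv), CH2Cl2, 40 °C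
Reagents that add atoms: none
Why: Olefin cross-metathesis of a terminal alkene with an acrylate is selective for the hetero-product and gives the E-enoate under thermodynamic control.

**Step 2**
Reactants: 3 methyl (2E)-5,5-dimethoxypent-2-enoate; 4 potassium trifluoro(vinyl)borate
Product: 5 methyl (3S)-3-(2,2-dimethoxyethyl)pent-4-enoate
Conditions: [Rh(cod)2]BF4 (3 mol%), (R)-BINAP (3.3 mol%), NaHCO3 (1 equiv), toluene/H2O 10:1, 100 °C
Reagents that add atoms: none
Why: Hayashi–Miyaura rhodium-catalysed asymmetric conjugate addition, in which the (R)-BINAP complex is expected (by analogy with aryl additions to E-enoates) to deliver the vinyl group to the α-re face and so set the C4 stereocentre as 3S, the bicarbonate buffer protecting the acetal.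

**Step 3**
Reactants: 5 methyl (3S)-3-(2,2-dimethoxyethyl)pent-4-enoate
Product: 8 methyl (3R)-3-(2,2-dimethoxyethyl)-2-methylidenepent-4-enoate, via Mannich base 6 (not isolated), via trimethylammonium iodide 7 (not isolated)
Conditions: LiN(iPr)2, THF, −78 °C; Me2N=CH2 I (Eschenmoser's salt), −78→0 °C; MeI, MeOH, rt; NaHCO3 (aq), CH2Cl2, rt
Reagents that add atoms: Eschenmoser's salt, C=[N+](C)C.[I-]
Why: Ester enolate aminomethylation (Mannich reaction) followed by quaternisation and mild-base Hofmann-type elimination installs the α-methylene group without touching the adjacent stereocentre (the descriptor changes to R only through CIP priorities).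

**Step 4**
Reactants: 9 pent-3-yn-1-ol
Product: 10 (3E)-4-iodopent-3-en-1-ol
Conditions: Cp2Zr(H)Cl (2.5 equiv), THF, rt→40 °C; I2, 0 °C; 1 M HCl work-up
Reagents that add atoms: iodine, II
Why: Schwartz hydrozirconation is a syn addition that, after equilibration, places zirconium on the methyl-bearing alkyne carbon, and iodinolysis with retention gives the E-alkenyl iodide.

**Step 5**
Reactants: 10 (3E)-4-iodopent-3-en-1-ol
Product: 11 (2E)-5-chloro-2-iodopent-2-ene
Conditions: PPh3, N-chlorosuccinimide, CH2Cl2, 0 °C→rt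
Reagents that add atoms: N-chlorosuccinimide, ClN1C(=O)CCC1=O
Why: Appel-type chlorination converts the primary alcohol to a chloride that is inert in every step up to the Finkelstein exchange.

**Step 6**
Reactants: 8 methyl (3R)-3-(2,2-dimethoxyethyl)-2-methylidenepent-4-enoate; 11 (2E)-5-chloro-2-iodopent-2-ene
Product: 13 methyl (3S,6E)-9-chloro-3-(2,2-dimethoxyethyl)-6-methyl-2-methylidenenon-6-enoate, via B-alkyl-9-BBN adduct 12 (not isolated)
Conditions: 8, 9-BBN (1.05 equiv), THF, 0 °C→rt; then 11, Pd(dppf)Cl2 (5 mol%), AsPh3, Cs2CO3, DMF/H2O, rt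
Reagents that add atoms: none
Why: B-alkyl Suzuki–Miyaura coupling, in which 9-BBN hydroborates the monosubstituted vinyl group in preference to the conjugated, hindered acrylate and the alkylborane couples with the alkenyl iodide with retention, giving the E-trisubstituted alkene.

**Step 7**
Reactants: 13 methyl (3S,6E)-9-chloro-3-(2,2-dimethoxyethyl)-6-methyl-2-methylidenenon-6-enoate
Product: 14 methyl (3S)-5-[(2R,3R)-3-(2-chloroethyl)-2-methyloxiran-2-yl]-3-(2,2-dimethoxyethyl)-2-methylidenepentanoate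
Conditions: D-fructose-derived Shi ketone (30 mol%), KHSO5 (Oxone), K2CO3, Bu4NHSO4, MeCN/dimethoxymethane/aq. Na2B4O7 buffer (pH 10.5), 0 °C
Reagents that add atoms: potassium peroxymonosulfate, [K+].[O-]S(=O)(=O)OO
Why: Shi asymmetric epoxidation, in which the chiral dioxirane attacks the only electron-rich alkene through the spiro transition state to give the (R,R)-epoxide while the acrylate is inert.

**Step 8**
Reactants: 14 methyl (3S)-5-[(2R,3R)-3-(2-chloroethyl)-2-methyloxiran-2-yl]-3-(2,2-dimethoxyethyl)-2-methylidenepentanoate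
Product: 16 (4S,7S)-7-[(1R)-3-chloro-1-hydroxypropyl]-4-(2,2-dimethoxyethyl)-7-methyl-3-methylideneoxepan-2-one, via epoxy acid 15 (not isolated)
Conditions: LiOH, THF/H2O, 0 °C→rt; 1 M HCl to pH 4; then PPTS (20 mol%), CH2Cl2 (0.01 M), rt
Reagents that add atoms: lithium hydroxide, [Li+].[OH-]
Why: Saponification followed by acid-catalysed 7-exo-tet epoxide opening, in which the carboxylic acid attacks the tertiary epoxide carbon with inversion (C1 becomes S) and leaves the C14 oxygen in place (R), the 8-membered alternative being disfavoured.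

**Step 9**
Reactants: 16 (4S,7S)-7-[(1R)-3-chloro-1-hydroxypropyl]-4-(2,2-dimethoxyethyl)-7-methyl-3-methylideneoxepan-2-one
Product: 17 (1R)-3-chloro-1-[(2S,5S)-5-(2,2-dimethoxyethyl)-2-methyl-6-methylidene-7-oxooxepan-2-yl]propyl acetate
Conditions: Ac2O, DMAP, pyridine, CH2Cl2, rt
Reagents that add atoms: acetic anhydride, CC(=O)OC(C)=O
Why: DMAP-catalysed acylation of the only free hydroxyl installs the C14 acetate with retention.

**Step 10**
Reactants: 17 (1R)-3-chloro-1-[(2S,5S)-5-(2,2-dimethoxyethyl)-2-methyl-6-methylidene-7-oxooxepan-2-yl]propyl acetate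
Product: 19 (1R)-3-iodo-1-[(2S,5S)-2-methyl-6-methylidene-7-oxo-5-(2-oxoethyl)oxepan-2-yl]propyl acetate, via iodo acetal 18 (not isolated)
Conditions: NaI (10 equiv), acetone, 56 °C; then 1 M HCl (aq), rt
Reagents that add atoms: sodium iodide, [Na+].[I-]; water, O
Why: Finkelstein halide exchange (SN2 at the primary chloride) followed by acid-catalysed acetal hydrolysis in the same acetone solution gives the iodo aldehyde without affecting acetate or lactone.

**Step 11**
Reactants: 20 but-2-yn-1-ol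
Product: 21 (2Z)-3-iodobut-2-en-1-ol
Conditions: NaAlH2(OCH2CH2OMe)2, Et2O, 0 °C→rt; I2, THF, −78→0 °C
Reagents that add atoms: iodine, II
Why: Hydroxyl-directed trans-hydroalumination of the propargylic alcohol puts aluminium on C3 cis to the CH2O group, and iodinolysis with retention gives the Z-iodide.

**Step 12**
Reactants: 21 (2Z)-3-iodobut-2-en-1-ol
Product: 22 (2Z)-1-bromo-3-iodobut-2-ene
Conditions: CBr4, PPh3, CH2Cl2, 0 °C
Reagents that add atoms: carbon tetrabromide, BrC(Br)(Br)Br
Why: Appel bromination converts the allylic alcohol to the bromide without allylic transposition or loss of alkene geometry.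

**Step 13**
Reactants: 22 (2Z)-1-bromo-3-iodobut-2-ene; 23 prop-1-yn-1-ylmagnesium bromide
Product: 24 (2Z)-2-iodohept-2-en-5-yne
Conditions: CuI (10 mol%), THF, 0 °C→rt
Reagents that add atoms: none
Why: Copper-catalysed alkynyl Grignard/allylic bromide coupling occurs by SN2 at the unhindered primary carbon and leaves the alkenyl iodide untouched.

**Step 14**
Reactants: 24 (2Z)-2-iodohept-2-en-5-yne; 19 (1R)-3-iodo-1-[(2S,5S)-2-methyl-6-methylidene-7-oxo-5-(2-oxoethyl)oxepan-2-yl]propyl acetate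
Product: 28 (1R)-3-iodo-1-[(2S,5S)-5-[(2S,3E,6Z)-7-iodo-3-methyl-2-(triethylsilyloxy)octa-3,6-dien-1-yl]-2-methyl-6-methylidene-7-oxooxepan-2-yl]propyl acetate, via alkenylzirconocene chloride 25 (not isolated), via alkenyl(methyl)zinc 26 (not isolated), via methylzinc alkoxide 27 (not isolated)
Conditions: 24 (1.5 equiv), Cp2Zr(H)Cl (1.6 equiv), CH2Cl2, rt; −65 °C, ZnMe2 (1.5 equiv), toluene; (+)-MIB (10 mol%), then 19, −30→0 °C; then 2,6-lutidine, TESOTf, −40 °C
Reagents that add atoms: triethylsilyl trifluoromethanesulfonate, CC[Si](CC)(CC)OS(=O)(=O)C(F)(F)F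
Why: Hydrozirconation/zinc transmetalation/aldehyde addition (Wipf-type alkenylzinc addition), in which syn Zr–H addition places the metal on the methyl-bearing alkyne carbon (7E) and the amino alcohol (+)-MIB is chosen to direct the alkenyl group to the aldehyde face giving 6S, the zinc alkoxide then being silylated in situ.

**Step 15**
Reactants: 28 (1R)-3-iodo-1-[(2S,5S)-5-[(2S,3E,6Z)-7-iodo-3-methyl-2-(triethylsilyloxy)octa-3,6-dien-1-yl]-2-methyl-6-methylidene-7-oxooxepan-2-yl]propyl acetate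
Product: 31 target CNP0130972.9, via alkylzinc iodide 29 (not isolated), via macrocyclic triethylsilyl ether 30 (not isolated)
Conditions: Zn dust (activated with BrCH2CH2Br, TMSCl), THF, 35 °C; syringe pump into PdCl2(dppf) (10 mol%), THF/NMP, 50 °C, 1 mM; then 1 M HCl, THF, 0 °C
Reagents that add atoms: none
Why: Intramolecular Negishi sp3–sp2 coupling, in which zinc inserts only into the primary alkyl iodide and palladium-catalysed coupling with the alkenyl iodide closes the 14-membered ring with retention of the 10Z geometry, the acid work-up removing the silyl group.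

**Compound list**
1 | 4,4-dimethoxybut-1-ene | C=CCC(OC)OC | starting material
2 | methyl acrylate | C=CC(=O)OC | starting material
3 | methyl (2E)-5,5-dimethoxypent-2-enoate | COC(=O)/C=C/CC(OC)OC | intermediate
4 | potassium trifluoro(vinyl)borate | C=C[B-](F)(F)F.[K+] | starting material
5 | methyl (3S)-3-(2,2-dimethoxyethyl)pent-4-enoate | C=C[C@H](CC(=O)OC)CC(OC)OC | intermediate
6 | Mannich base: methyl 2-[(dimethylamino)methyl]-3-(2,2-dimethoxyethyl)pent-4-enoate, C3 as in 5, C2 epimers | C=C[C@H](C(CN(C)C)C(=O)OC)CC(OC)OC | intermediate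
7 | [3-(2,2-dimethoxyethyl)-2-(methoxycarbonyl)pent-4-en-1-yl]trimethylammonium iodide, C3 as in 5, C2 epimers | C=C[C@H](C(C[N+](C)(C)C)C(=O)OC)CC(OC)OC.[I-] | intermediate
8 | methyl (3R)-3-(2,2-dimethoxyethyl)-2-methylidenepent-4-enoate | C=C[C@H](C(=C)C(=O)OC)CC(OC)OC | intermediate
9 | pent-3-yn-1-ol | CC#CCCO | starting material
10 | (3E)-4-iodopent-3-en-1-ol | C/C(I)=C\CCO | intermediate
11 | (2E)-5-chloro-2-iodopent-2-ene | C/C(I)=C\CCCl | intermediate
12 | methyl (3S)-5-(9-borabicyclo[3.3.1]nonan-9-yl)-3-(2,2-dimethoxyethyl)-2-methylidenepentanoate | B1(CC[C@H](C(=C)C(=O)OC)CC(OC)OC)C2CCCC1CCC2 | intermediate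
13 | methyl (3S,6E)-9-chloro-3-(2,2-dimethoxyethyl)-6-methyl-2-methylidenenon-6-enoate | ClCC/C=C(\C)CC[C@H](C(=C)C(=O)OC)CC(OC)OC | intermediate
14 | methyl (3S)-5-[(2R,3R)-3-(2-chloroethyl)-2-methyloxiran-2-yl]-3-(2,2-dimethoxyethyl)-2-methylidenepentanoate | ClCC[C@H]1O[C@]1(C)CC[C@H](C(=C)C(=O)OC)CC(OC)OC | intermediate
15 | (3S)-5-[(2R,3R)-3-(2-chloroethyl)-2-methyloxiran-2-yl]-3-(2,2-dimethoxyethyl)-2-methylidenepentanoic acid | ClCC[C@H]1O[C@]1(C)CC[C@H](C(=C)C(=O)O)CC(OC)OC | intermediate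
16 | (4S,7S)-7-[(1R)-3-chloro-1-hydroxypropyl]-4-(2,2-dimethoxyethyl)-7-methyl-3-methylideneoxepan-2-one | C=C1C(=O)O[C@@]([C@H](O)CCCl)(C)CC[C@H]1CC(OC)OC | intermediate
17 | (1R)-3-chloro-1-[(2S,5S)-5-(2,2-dimethoxyethyl)-2-methyl-6-methylidene-7-oxooxepan-2-yl]propyl acetate | C=C1C(=O)O[C@@]([C@H](OC(C)=O)CCCl)(C)CC[C@H]1CC(OC)OC | intermediate
18 | (1R)-1-[(2S,5S)-5-(2,2-dimethoxyethyl)-2-methyl-6-methylidene-7-oxooxepan-2-yl]-3-iodopropyl acetate | C=C1C(=O)O[C@@]([C@H](OC(C)=O)CCI)(C)CC[C@H]1CC(OC)OC | intermediate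
19 | (1R)-3-iodo-1-[(2S,5S)-2-methyl-6-methylidene-7-oxo-5-(2-oxoethyl)oxepan-2-yl]propyl acetate | C=C1C(=O)O[C@@]([C@H](OC(C)=O)CCI)(C)CC[C@H]1CC=O | intermediate
20 | but-2-yn-1-ol | CC#CCO | starting material
21 | (2Z)-3-iodobut-2-en-1-ol | C/C(I)=C/CO | intermediate
22 | (2Z)-1-bromo-3-iodobut-2-ene | C/C(I)=C/CBr | intermediate
23 | prop-1-yn-1-ylmagnesium bromide | CC#C[Mg]Br | starting material
24 | (2Z)-2-iodohept-2-en-5-yne | C/C(I)=C/CC#CC | intermediate
25 | chlorobis(cyclopentadienyl)[(2E,5Z)-6-iodohepta-2,5-dien-2-yl]zirconium | C/C(I)=C/C/C=C(\C)[Zr](Cl)(C1C=CC=C1)C1C=CC=C1 | intermediate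
26 | [(2E,5Z)-6-iodohepta-2,5-dien-2-yl](methyl)zinc | C/C(I)=C/C/C=C(\C)[Zn]C | intermediate
27 | methylzinc alkoxide of the 6S adduct of 26 to 19 | C=C1C(=O)O[C@@]([C@H](OC(C)=O)CCI)(C)CC[C@H]1C[C@H](O[Zn]C)/C(C)=C/C/C=C(/C)I | intermediate
28 | (1R)-3-iodo-1-[(2S,5S)-5-[(2S,3E,6Z)-7-iodo-3-methyl-2-(triethylsilyloxy)octa-3,6-dien-1-yl]-2-methyl-6-methylidene-7-oxooxepan-2-yl]propyl acetate | C=C1C(=O)O[C@@]([C@H](OC(C)=O)CCI)(C)CC[C@H]1C[C@H](O[Si](CC)(CC)CC)/C(C)=C/C/C=C(/C)I | intermediate
29 | alkylzinc iodide of 28 (C–ZnI in place of the primary C–I) | C=C1C(=O)O[C@@]([C@H](OC(C)=O)CC[Zn]I)(C)CC[C@H]1C[C@H](O[Si](CC)(CC)CC)/C(C)=C/C/C=C(/C)I | intermediate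
30 | 6-O-triethylsilyl ether of the target | C=C1C(=O)O[C@@]2(C)CC[C@H]1C[C@H](O[Si](CC)(CC)CC)/C(C)=C/C/C=C(/C)CC[C@H]2OC(C)=O | intermediate
31 | target CNP0130972.9: (1S,4S,6S,7E,10Z,14R) 14-membered carbocycle bridged by the α-methylene ε-lactone C4–C(=CH2)–C(=O)–O–C1, with 1-Me, 6-OH, 7-Me, 11-Me, 14-OAc | C=C1C(=O)O[C@@]2(C)CC[C@H]1C[C@H](O)/C(C)=C/C/C=C(/C)CC[C@H]2OC(C)=O | target

**Totals**
Total step count: 15. Longest linear sequence: 10 steps (1, 2, 3, 6, 7, 8, 9, 10, 14, 15).

**Steps most likely to fail, with fallbacks**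

Step 15 (macrocyclic alkylzinc coupling). If ring closure of 28 fails, the two junctions are made in the opposite order and the ring is closed at C6–C7 instead. Setting out from chloro acetal 17, NaI in acetone without acid gives iodo acetal 18, which is isolated. Zinc insertion gives the acetal alkylzinc iodide F1, which is coupled bimolecularly with the alkenyl iodide of 24 (PdCl2(dppf), THF/NMP) to give the acetal enyne F2. Aqueous HCl in acetone releases the ynal F3. A nickel-catalysed reductive alkyne–aldehyde macrocyclisation (Ni(cod)2, the N-heterocyclic carbene 1,3-bis(2,6-diisopropylphenyl)imidazol-2-ylidene, Et3SiH, toluene, high dilution) forms the C–C bond at the methyl-bearing alkyne carbon by syn addition (7E) and gives the macrocyclic silyl ether 30, where the route is rejoined before the acid work-up to 31. The C6 epimers would be separated there, and the enoate is the main liability toward nickel.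

Step 14 (facial selectivity and chemoselectivity of the alkenylzinc addition). If the ligand-controlled addition gives poor selectivity at C6, the stereocentre is set by ketone reduction instead. Setting out from 19 and 24, the same alkenylzinc reagent is added without MIB and without the silyl trap to give the C6-epimeric allylic alcohols F4. Dess–Martin periodinane converts both into the single enone F5. (R)-Me-CBS oxazaborolidine with catecholborane (toluene, −78 °C) reduces it to the 6S alcohol F6, and TESOTf/2,6-lutidine then gives 28, where the route is rejoined.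

Step 2 (rhodium-catalysed vinyl addition to an acyclic enoate carrying an acetal). If this addition is inefficient or poorly selective, the C3–C4 bond is made instead by copper-catalysed conjugate addition of the whole C7 chain, which also removes the Suzuki step. Setting out from enoate 3, the chain is built from 4-bromobut-1-yne F7: carboalumination (AlMe3, Cp2ZrCl2), conversion to the ate complex with n-BuLi and opening of ethylene oxide give (3E)-6-bromo-4-methylhex-3-en-1-ol F8. PPh3/N-chlorosuccinimide gives (3E)-1-bromo-6-chloro-3-methylhex-3-ene F9, and Mg inserts at the bromide only to give the Grignard reagent F10. F10 adds to 3 under CuBr·SMe2/Josiphos catalysis (tert-butyl methyl ether, −78 °C; ligand enantiomer chosen for 3S) to give the saturated ester F11. Enolate aminomethylation as in step 3 (Mannich base F12, ammonium iodide F13) and elimination give 13, where the route is rejoined; compounds 4, 5, 8, 9, 10, 11 and 12 are then not needed.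

**Further compounds**
F1 | step 15 | iodo[(3R)-3-acetoxy-3-[(2S,5S)-5-(2,2-dimethoxyethyl)-2-methyl-6-methylidene-7-oxooxepan-2-yl]propyl]zinc | C=C1C(=O)O[C@@]([C@H](OC(C)=O)CC[Zn]I)(C)CC[C@H]1CC(OC)OC
F2 | step 15 | (1R,4Z)-1-[(2S,5S)-5-(2,2-dimethoxyethyl)-2-methyl-6-methylidene-7-oxooxepan-2-yl]-4-methylnon-4-en-7-yn-1-yl acetate | C=C1C(=O)O[C@@]([C@H](OC(C)=O)CC/C(C)=C\CC#CC)(C)CC[C@H]1CC(OC)OC
F3 | step 15 | (1R,4Z)-4-methyl-1-[(2S,5S)-2-methyl-6-methylidene-7-oxo-5-(2-oxoethyl)oxepan-2-yl]non-4-en-7-yn-1-yl acetate | C=C1C(=O)O[C@@]([C@H](OC(C)=O)CC/C(C)=C\CC#CC)(C)CC[C@H]1CC=O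
F4 | step 14 | (1R)-1-[(2S,5S)-5-[(3E,6Z)-2-hydroxy-7-iodo-3-methylocta-3,6-dien-1-yl]-2-methyl-6-methylidene-7-oxooxepan-2-yl]-3-iodopropyl acetate, both C2' epimers | C=C1C(=O)O[C@@]([C@H](OC(C)=O)CCI)(C)CC[C@H]1CC(O)/C(C)=C/C/C=C(/C)I
F5 | step 14 | (1R)-3-iodo-1-[(2S,5S)-5-[(3E,6Z)-7-iodo-3-methyl-2-oxoocta-3,6-dien-1-yl]-2-methyl-6-methylidene-7-oxooxepan-2-yl]propyl acetate | C=C1C(=O)O[C@@]([C@H](OC(C)=O)CCI)(C)CC[C@H]1CC(=O)/C(C)=C/C/C=C(/C)I
F6 | step 14 | (1R)-1-[(2S,5S)-5-[(2S,3E,6Z)-2-hydroxy-7-iodo-3-methylocta-3,6-dien-1-yl]-2-methyl-6-methylidene-7-oxooxepan-2-yl]-3-iodopropyl acetate | C=C1C(=O)O[C@@]([C@H](OC(C)=O)CCI)(C)CC[C@H]1C[C@H](O)/C(C)=C/C/C=C(/C)I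
F7 | step 2 | 4-bromobut-1-yne | C#CCCBr
F8 | step 2 | (3E)-6-bromo-4-methylhex-3-en-1-ol | OCC/C=C(\C)CCBr
F9 | step 2 | (3E)-1-bromo-6-chloro-3-methylhex-3-ene | ClCC/C=C(\C)CCBr
F10 | step 2 | [(3E)-6-chloro-3-methylhex-3-en-1-yl]magnesium bromide | ClCC/C=C(\C)CC[Mg]Br
F11 | step 2 | methyl (3S,6E)-9-chloro-3-(2,2-dimethoxyethyl)-6-methylnon-6-enoate | ClCC/C=C(\C)CC[C@H](CC(=O)OC)CC(OC)OC
F12 | step 2 | methyl (6E)-9-chloro-2-[(dimethylamino)methyl]-3-(2,2-dimethoxyethyl)-6-methylnon-6-enoate, C3 as in F11, C2 epimers | ClCC/C=C(\C)CC[C@H](C(CN(C)C)C(=O)OC)CC(OC)OC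
F13 | step 2 | [(6E)-9-chloro-3-(2,2-dimethoxyethyl)-2-(methoxycarbonyl)-6-methylnon-6-en-1-yl]trimethylammonium iodide, C3 as in F11, C2 epimers | ClCC/C=C(\C)CC[C@H](C(C[N+](C)(C)C)C(=O)OC)CC(OC)OC.[I-]
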